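**Plan**

- Locants (germacrane): carbocycle C1–C10 with C2=O, C5–OH, C6–O(lactone), C7–C11, C8–O‑tiglate; C12 = lactone C=O, C13 = exocyclic CH2.
- Cuts: (i) lactone O–C6 together with C11–C12 (CO2 is taken out, leaving a cis‑5,6‑epoxide and a C11 vinyl bromide); (ii) ring bond C2–C3 (enal + vinyl iodide); (iii) C5=C6 (Wittig); (iv) C7–C8 (aldol); (v) tiglate C–O.
- Enabling feature: in the five‑membered ring O–C6–C7–C11–C12 the acyloxy carbon C6 is vicinal and threo to the free C5 carbinol, the signature of a γ,δ‑epoxy acid whose C12 carboxylate has opened a cis‑epoxide at C6.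
- Forward: chain C2–C1=C10–C9–C8–C7–C6 by aldol, C5=C6 by Wittig, epoxide, tiglate, then the lactone ring by CO2 capture, last the ten‑membered ring at C2–C3 and the ketone.
- Stereochemistry: C7/C8 from an Evans syn‑aldol ((R)‑benzyloxazolidinone); C5/C6 from hydroxyl‑directed epoxidation of the Z‑alkene under 1,3‑allylic strain control by C7, then SN2 inversion at C6; Z‑alkenes from a lactone ring, an anti‑carbomagnesiation and a Z‑Wittig.
- Helpers, all removed later: C11–Br, the epoxide, C3–SiMe3 (masked iodide), the C2 diethylamide (masked aldehyde that also keeps C10=C1 electron‑poor), TES on O8, the oxazolidinone.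

Key step: step 16

Remark: 1, 4, 5, 14 and 25 are taken as catalogue chemicals; all C‑locants below are the germacrane locants defined in the plan.

Step 1
Reactants: 1 4-methyl-5,6-dihydro-2H-pyran-2-one
Product: 2 (Z)-N,N-diethyl-5-hydroxy-3-methylpent-2-enamide
Conditions: AlMe3, Et2NH, CH2Cl2, 0 → 25 °C; aq. potassium sodium tartrate
Reagents that add atoms: diethylamine CCNCC
Why: Aluminium‑amide aminolysis of the lactone (Weinreb‑type amidation) should open the ring at the acyl C–O bond and carry the ring‑enforced Z geometry of C10=C1 into the chain, while the tertiary enamide keeps this alkene electron‑poor for step 14.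

Step 2
Reactants: 2 (Z)-N,N-diethyl-5-hydroxy-3-methylpent-2-enamide
Product: 3 (Z)-N,N-diethyl-3-methyl-5-oxopent-2-enamide
Conditions: DMP, NaHCO3, CH2Cl2, 0 °C; used crude
Reagents that add atoms: none
Why: Buffered Dess–Martin oxidation of the primary alcohol should give the β,γ‑unsaturated aldehyde (C8) without moving the alkene.

Step 3
Reactants: 4 3-bromobut-3-enoic acid; 5 (R)-4-benzyloxazolidin-2-one
Product: 7 (R)-4-benzyl-3-(3-bromobut-3-enoyl)oxazolidin-2-one, via mixed pivalic anhydride 6 (not isolated)
Conditions: PivCl, Et3N, THF, −20 °C; then 5, LiCl, 25 °C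
Reagents that add atoms: none
Why: N‑acylation of the oxazolidinone through the mixed anhydride with LiCl activation is the standard mild entry to Evans imides and avoids strong base next to the vinyl bromide.

Step 4
Reactants: 7 (R)-4-benzyl-3-(3-bromobut-3-enoyl)oxazolidin-2-one; 3 (Z)-N,N-diethyl-3-methyl-5-oxopent-2-enamide
Product: 9 (R)-4-benzyl-3-[(2R,3S,5Z)-2-(1-bromoethenyl)-7-(diethylamino)-3-hydroxy-5-methyl-7-oxohept-5-enoyl]oxazolidin-2-one, via dibutylboron Z-enolate 8 (not isolated)
Conditions: Bu2BOTf, iPr2NEt, CH2Cl2, −78 → 0 °C; then 3, −78 → 0 °C; pH 7 buffer, MeOH, H2O2, 0 °C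
Reagents that add atoms: none
Why: In this Evans syn‑aldol the Z‑boron enolate should react through a chair (Zimmerman–Traxler) transition state on the face away from the benzyl group, which sets C7 and C8 (7,8‑syn) in the absolute sense of the target.

Step 5
Reactants: 9 syn-aldol adduct
Product: 10 O8-triethylsilyl ether of 9
Conditions: TESOTf, 2,6-lutidine, CH2Cl2, −78 °C
Reagents that add atoms: triethylsilyl trifluoromethanesulfonate CC[Si](CC)(CC)OS(=O)(=O)C(F)(F)F
Why: Silylation of the secondary alcohol keeps the C8 oxygen out of the ylide chemistry of step 12 and away from the C2 amide.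

Step 6
Reactants: 10 O8-triethylsilyl ether of 9
Product: 11 (2Z,5S,6S)-6-(1-bromoethenyl)-N,N-diethyl-7-hydroxy-3-methyl-5-(triethylsilyloxy)hept-2-enamide
Conditions: LiBH4, MeOH (1 equiv), THF, 0 °C
Reagents that add atoms: none
Why: Reductive removal of the auxiliary with borohydride should give the C6 primary alcohol, the tertiary enamide and the vinyl bromide being inert to this reagent.

Step 7
Reactants: 11 C6 primary alcohol
Product: 12 (2Z,5S,6S)-6-(1-bromoethenyl)-N,N-diethyl-7-iodo-3-methyl-5-(triethylsilyloxy)hept-2-enamide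
Conditions: I2, PPh3, imidazole, CH2Cl2, 0 °C
Reagents that add atoms: iodine II
Why: Appel‑type iodination converts the primary alcohol into the iodide without touching the stereocentres.

Step 8
Reactants: 12 C6 primary iodide
Product: 13 C6 triphenylphosphonium iodide derived from 12
Conditions: PPh3, iPr2NEt (0.1 equiv), MeCN, 85 °C
Reagents that add atoms: triphenylphosphine c1ccc(cc1)P(c1ccccc1)c1ccccc1
Why: SN2 quaternisation of the phosphine by the β‑branched primary iodide is a well‑used route to such Wittig salts on heating.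

Step 9
Reactants: 14 prop-2-yn-1-ol
Product: 16 (Z)-3-iodo-2-methylprop-2-en-1-ol, via chelated alkenylmagnesium alkoxide 15 (not isolated)
Conditions: MeMgBr (2.5 equiv), CuI (10 mol %), THF, −10 → 25 °C; then I2, −10 °C
Reagents that add atoms: methylmagnesium bromide C[Mg]Br; iodine II
Why: Copper‑catalysed anti‑carbomagnesiation puts the methyl on C4 and the magnesium cis to the carbinol in a five‑membered chelate, so iodinolysis should give only the Z‑iodoalkene.

Step 10
Reactants: 16 (Z)-3-iodo-2-methylprop-2-en-1-ol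
Product: 19 (Z)-2-methyl-3-(trimethylsilyl)prop-2-en-1-ol, via O-trimethylsilyl ether 17 (not isolated), via vinyllithium 18 (not isolated)
Conditions: n-BuLi (1 equiv), TMSCl, THF, −78 °C; then t-BuLi (2.1 equiv), −78 → 0 °C; aq. NH4Cl
Reagents that add atoms: chlorotrimethylsilane C[Si](C)(C)Cl
Why: O‑silylation, iodine–lithium exchange with retention and retro‑[1,4]‑Brook migration of silicon to the cis vinyl carbon should give the Z‑vinylsilane, a masked vinyl iodide that nickel does not attack.

Step 11
Reactants: 19 (Z)-2-methyl-3-(trimethylsilyl)prop-2-en-1-ol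
Product: 20 (Z)-2-methyl-3-(trimethylsilyl)prop-2-enal
Conditions: MnO2, CH2Cl2, 25 °C
Reagents that add atoms: none
Why: Allylic oxidation with MnO2 gives the enal (C5) and leaves the C–Si bond and the alkene geometry alone.

Step 12
Reactants: 13 C6 triphenylphosphonium iodide; 20 (Z)-2-methyl-3-(trimethylsilyl)prop-2-enal
Product: 22 Z,Z-silyldiene Me3Si–C3H=C4(Me)–C5H=C6H–C7[C(Br)=CH2]–C8(OTES)–C9H2–C10(Me)=C1H–C2(O)NEt2, via phosphonium ylide 21 (not isolated)
Conditions: NaN(SiMe3)2, THF, −78 °C; then 20, −78 → −20 °C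
Reagents that add atoms: none
Why: Wittig olefination of a non‑stabilised ylide with an enal under salt‑free conditions (kinetic oxaphosphetane formation) should give the Z‑C5=C6 alkene.

Step 13
Reactants: 22 Z,Z-silyldiene
Product: 23 C8 homoallylic alcohol of 22
Conditions: PPTS, MeOH/CH2Cl2, 0 °C
Reagents that add atoms: none
Why: Mild acidic methanolysis removes the secondary TES ether while the vinylsilane and the enamide should stay.

Step 14
Reactants: 23 C8 homoallylic alcohol
Product: 24 cis-5,6-epoxide of 23
Conditions: VO(acac)2 (10 mol %), t-BuOOH (decane), CH2Cl2, 0 → 25 °C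
Reagents that add atoms: tert-butyl hydroperoxide CC(C)(C)OO
Why: In this hydroxyl‑directed epoxidation of a Z‑homoallylic alcohol the vanadate ester should deliver oxygen only to C5=C6 (the other alkenes within reach are a vinyl bromide and an enamide) and from the face that carries C8 in the conformer with H7 eclipsing the alkene (1,3‑allylic strain), which sets C5 and C6.

Step 15
Reactants: 24 cis-5,6-epoxy alcohol; 25 (E)-2-methylbut-2-enoyl chloride (tigloyl chloride)
Product: 26 O8-tiglate of 24
Conditions: 25, pyridine, DMAP (0.2 equiv), CH2Cl2, 0 °C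
Reagents that add atoms: none
Why: DMAP‑catalysed acylation of the secondary alcohol installs the tiglate and caps O8 before any C12 carboxyl exists that could lactonise onto it.

Step 16
Reactants: 26 epoxy tiglate with C11–Br
Product: 28 α-methylene-γ-butyrolactone with free C5–OH, via manganese epoxy acrylate 27 (not isolated)
Conditions: NiBr2(dme) (10 mol %), 4,4′-di-tert-butyl-2,2′-bipyridine (12 mol %), Mn powder (3 equiv), CO2 (1 atm), DMF, 25 °C; then 45 °C; aq. NH4Cl
Reagents that add atoms: carbon dioxide O=C=O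
Why: Proposed new method: zerovalent nickel should insert into the C11–Br bond, manganese should reduce the alkenylnickel species to the monovalent state, this should add to CO2 to make the C11–C12 bond, and the manganese carboxylate 27 so released should open the cis‑5,6‑epoxide at C6 to make the O–C6 bond. The closest known reaction types are the nickel‑catalysed reductive carboxylation of alkenyl and aryl halides with CO2 and the lactonisation of γ,δ‑epoxy carboxylates, and only their coupling in one flask is new. The five‑membered lactone ring O–C6–C7–C11–C12 closes by 5‑exo‑tet attack of a carboxylate oxygen. C6 is set by SN2 inversion and C5 keeps the epoxide oxygen as its hydroxyl, so both follow from the epoxide, and the trans ring fusion follows because C11 sits on the face of C7 opposite to the epoxide oxygen in the conformer with H7 eclipsing the former alkene axis. The step needs insertion into C–Br in preference to ionisation of the vinyl epoxide, which the fast oxidative addition of bipyridine‑ligated nickel to an unhindered C(sp2)–Br bond and the hindered silyl‑substituted trisubstituted alkene should secure, and attack at C6 in preference to allylic C5, which the five‑ over six‑membered transition state in a halide‑poor medium without added Lewis acid should secure. The tiglate, the tertiary enamide and the vinylsilane carry no bond that nickel or manganese attack under these conditions.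

Step 17
Reactants: 28 hydroxy lactone with C3–SiMe3
Product: 29 hydroxy lactone with Z-C3–I
Conditions: NIS, (CF3)2CHOH, 0 °C
Reagents that add atoms: N-iodosuccinimide O=C1CCC(=O)N1I
Why: Iododesilylation (electrophilic ipso‑substitution through a β‑silyl cation) should unmask the vinyl iodide with retention, the other alkenes being electron‑poor.

Step 18
Reactants: 29 vinyl iodide diethylamide
Product: 30 Z-enal (C2 aldehyde) of 29
Conditions: Cp2Zr(H)Cl (2.5 equiv), THF, 25 °C, 20 min; then SiO2, H2O
Reagents that add atoms: none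
Why: Hydrozirconation of the tertiary amide carbonyl and hydrolysis of the zirconated hemiaminal (amide‑to‑aldehyde reduction) should give the Z‑enal while the lactone and the tiglate are left.

Step 19
Reactants: 30 Z-enal with Z-vinyl iodide
Product: 31 ten-membered 2,5-diol (C2 epimers)
Conditions: CrCl2 (10 equiv), NiCl2 (0.1 equiv), DMSO/THF, 0.002 M (syringe pump), 25 °C
Reagents that add atoms: none
Why: In this Nozaki–Hiyama–Kishi reaction nickel‑catalysed formation of the alkenylchromium species from the vinyl iodide with retention and its aldehyde‑selective addition should close the ten‑membered ring at C2–C3 under high dilution, the C2 configuration being irrelevant.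

Step 20
Reactants: 31 ten-membered 2,5-diol
Product: 32 target (CNP0230565.1)
Conditions: MnO2, CH2Cl2, 0 → 25 °C
Reagents that add atoms: none
Why: MnO2 should oxidise the doubly allylic C2 alcohol much faster than the singly allylic C5 alcohol, which is also deactivated by the vicinal acyloxy group, to give the cross‑conjugated Z,Z‑dienone.

**Compound list**

1 | 4-methyl-5,6-dihydro-2H-pyran-2-one | CC1=CC(=O)OCC1 | starting material
2 | (Z)-N,N-diethyl-5-hydroxy-3-methylpent-2-enamide | CCN(CC)C(=O)/C=C(/C)CCO | intermediate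
3 | (Z)-N,N-diethyl-3-methyl-5-oxopent-2-enamide | CCN(CC)C(=O)/C=C(/C)CC=O | intermediate
4 | 3-bromobut-3-enoic acid | C=C(Br)CC(=O)O | starting material
5 | (R)-4-benzyloxazolidin-2-one | O=C1N[C@H](Cc2ccccc2)CO1 | starting material
6 | 3-bromobut-3-enoic pivalic anhydride | C=C(Br)CC(=O)OC(=O)C(C)(C)C | intermediate
7 | (R)-4-benzyl-3-(3-bromobut-3-enoyl)oxazolidin-2-one | O=C1OC[C@@H](Cc2ccccc2)N1C(=O)CC(Br)=C | intermediate
8 | dibutylboron (Z)-enolate of 7 | O=C1OC[C@@H](Cc2ccccc2)N1/C(OB(CCCC)CCCC)=C/C(Br)=C | intermediate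
9 | (R)-4-benzyl-3-[(2R,3S,5Z)-2-(1-bromoethenyl)-7-(diethylamino)-3-hydroxy-5-methyl-7-oxohept-5-enoyl]oxazolidin-2-one | O=C1OC[C@@H](Cc2ccccc2)N1C(=O)[C@H](C(Br)=C)[C@@H](O)C/C(C)=C\C(=O)N(CC)CC | intermediate
10 | O8-triethylsilyl ether of 9 | O=C1OC[C@@H](Cc2ccccc2)N1C(=O)[C@H](C(Br)=C)[C@@H](O[Si](CC)(CC)CC)C/C(C)=C\C(=O)N(CC)CC | intermediate
11 | (2Z,5S,6S)-6-(1-bromoethenyl)-N,N-diethyl-7-hydroxy-3-methyl-5-(triethylsilyloxy)hept-2-enamide | OC[C@H](C(Br)=C)[C@@H](O[Si](CC)(CC)CC)C/C(C)=C\C(=O)N(CC)CC | intermediate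
12 | (2Z,5S,6S)-6-(1-bromoethenyl)-N,N-diethyl-7-iodo-3-methyl-5-(triethylsilyloxy)hept-2-enamide | IC[C@H](C(Br)=C)[C@@H](O[Si](CC)(CC)CC)C/C(C)=C\C(=O)N(CC)CC | intermediate
13 | C6 triphenylphosphonium iodide derived from 12 | c1ccccc1[P+](c1ccccc1)(c1ccccc1)C[C@H](C(Br)=C)[C@@H](O[Si](CC)(CC)CC)C/C(C)=C\C(=O)N(CC)CC.[I-] | intermediate
14 | prop-2-yn-1-ol | C#CCO | starting material
15 | (Z)-alkenylmagnesium bromide alkoxide from carbomagnesiation of 14 | Br[Mg]/C=C(/C)CO[Mg]Br | intermediate
16 | (Z)-3-iodo-2-methylprop-2-en-1-ol | I/C=C(/C)CO | intermediate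
17 | O-trimethylsilyl ether of 16 | I/C=C(/C)CO[Si](C)(C)C | intermediate
18 | (Z)-vinyllithium from 17 | [Li]/C=C(/C)CO[Si](C)(C)C | intermediate
19 | (Z)-2-methyl-3-(trimethylsilyl)prop-2-en-1-ol | C[Si](C)(C)/C=C(/C)CO | intermediate
20 | (Z)-2-methyl-3-(trimethylsilyl)prop-2-enal | C[Si](C)(C)/C=C(/C)C=O | intermediate
21 | phosphonium ylide from 13 | c1ccccc1P(c1ccccc1)(c1ccccc1)=C[C@H](C(Br)=C)[C@@H](O[Si](CC)(CC)CC)C/C(C)=C\C(=O)N(CC)CC | intermediate
22 | Z,Z-silyldiene (Z-C3=C4, Z-C5=C6; C7, C8 as in 9; O8–TES) | C[Si](C)(C)/C=C(/C)\C=C/[C@H](C(Br)=C)[C@@H](O[Si](CC)(CC)CC)C/C(C)=C\C(=O)N(CC)CC | intermediate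
23 | C8 homoallylic alcohol of 22 | C[Si](C)(C)/C=C(/C)\C=C/[C@H](C(Br)=C)[C@@H](O)C/C(C)=C\C(=O)N(CC)CC | intermediate
24 | cis-5,6-epoxide of 23 (epoxide oxygen anti to C11 along C6–C7) | C[Si](C)(C)/C=C(/C)[C@@H]1O[C@@H]1[C@H](C(Br)=C)[C@@H](O)C/C(C)=C\C(=O)N(CC)CC | intermediate
25 | (E)-2-methylbut-2-enoyl chloride (tigloyl chloride) | ClC(=O)/C(C)=C/C | starting material
26 | O8-tiglate of 24 | C[Si](C)(C)/C=C(/C)[C@@H]1O[C@@H]1[C@H](C(Br)=C)[C@@H](OC(=O)/C(C)=C/C)C/C(C)=C\C(=O)N(CC)CC | intermediate
27 | manganese bromide salt of the C12 epoxy acrylate | C[Si](C)(C)/C=C(/C)[C@@H]1O[C@@H]1[C@H](C(=C)C(=O)[O-])[C@@H](OC(=O)/C(C)=C/C)C/C(C)=C\C(=O)N(CC)CC.[Mn+2].[Br-] | intermediate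
28 | trans-6,7-fused α-methylene-γ-butyrolactone with free C5–OH, C3–SiMe3, O8-tiglate and C2 diethylamide | C=C1C(=O)O[C@H]([C@@H](O)/C(C)=C\[Si](C)(C)C)[C@H]1[C@@H](OC(=O)/C(C)=C/C)C/C(C)=C\C(=O)N(CC)CC | intermediate
29 | Z-C3 vinyl iodide analogue of 28 | C=C1C(=O)O[C@H]([C@@H](O)/C(C)=C\I)[C@H]1[C@@H](OC(=O)/C(C)=C/C)C/C(C)=C\C(=O)N(CC)CC | intermediate
30 | Z-enal (C2 aldehyde) of 29 | C=C1C(=O)O[C@H]([C@@H](O)/C(C)=C\I)[C@H]1[C@@H](OC(=O)/C(C)=C/C)C/C(C)=C\C=O | intermediate
31 | ten-membered 2,5-diol (C2 epimers) | C=C1C(=O)O[C@H]2[C@H]1[C@@H](OC(=O)/C(C)=C/C)C/C(C)=C\C(O)/C=C(/C)[C@@H]2O | intermediate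
32 | CNP0230565.1 | C=C1C(=O)O[C@H]2[C@H]1[C@@H](OC(=O)/C(C)=C/C)C/C(C)=C\C(=O)/C=C(/C)[C@@H]2O | target

**Totals**

Total steps: 20. Longest linear sequence: 16 (steps 1, 2, 4–8, 12–20).

**Steps most likely to fail**

1. Step 16 (Proposed new method). The alkenylnickel species may be protonated before it captures CO2, or the vinyl epoxide may be lost to low‑valent nickel; late opening under acidic work‑up could also drift to the allylic carbon. The fallback sets out from 26 and returns at 28 with known chemistry. Palladium‑catalysed hydroxycarbonylation of the 2‑bromoalkene (Pd(OAc)2, PPh3, CO 1 atm, H2O, iPr2NEt, DMF, 50 °C) would give the free epoxy acrylic acid F1, which should lactonise through the same 5‑exo opening in the basic medium. Here C12 comes from CO and the lactone oxygen from water, so the two bonds are made in two events.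

2. Step 19. Oligomerisation may outrun closure of the strained ten‑membered ring, and slow oxidative addition may let the aldehyde be consumed by reductive dimerisation. The fallback sets out from 29 and returns at 32, making the C2–C3 bond as a ketone‑forming cross‑coupling. Stannylation (PdCl2(PPh3)2, (Me3Sn)2) would give the vinylstannane F2. Amide reduction with Cp2Zr(H)Cl would give the stannyl enal F3. Oxidation with NaClO2, NaH2PO4 and 2‑methylbut‑2‑ene would give the stannyl enoic acid F4. PhSH, DCC and DMAP would give the S‑phenyl thioester F5. Pd2(dba)3, tri(2‑furyl)phosphine and CuO2PPh2 in THF at high dilution (thioester–stannane coupling of the Liebeskind–Srogl type) would then close the ring directly to the dienone 32.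

3. Step 14. Facial selectivity may be poor if the conformer with H7 eclipsing the alkene is not dominant, and delivery to the diene terminus may be slow. The fallback sets out from 23 and returns at 24. Control is handed from the substrate to a catalyst: VO(OiPr)3 with a C2‑symmetric chiral bishydroxamic acid ligand and cumene hydroperoxide, the established catalyst‑controlled epoxidation of Z‑homoallylic alcohols. No new compound arises.

**Further compounds**

F1 | step 16 | free C12 epoxy acrylic acid (acid form of 27) | C[Si](C)(C)/C=C(/C)[C@@H]1O[C@@H]1[C@H](C(=C)C(=O)O)[C@@H](OC(=O)/C(C)=C/C)C/C(C)=C\C(=O)N(CC)CC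
F2 | step 19 | C3 trimethylstannyl analogue of 29 | C=C1C(=O)O[C@H]([C@@H](O)/C(C)=C\[Sn](C)(C)C)[C@H]1[C@@H](OC(=O)/C(C)=C/C)C/C(C)=C\C(=O)N(CC)CC
F3 | step 19 | stannyl Z-enal | C=C1C(=O)O[C@H]([C@@H](O)/C(C)=C\[Sn](C)(C)C)[C@H]1[C@@H](OC(=O)/C(C)=C/C)C/C(C)=C\C=O
F4 | step 19 | stannyl Z-enoic acid | C=C1C(=O)O[C@H]([C@@H](O)/C(C)=C\[Sn](C)(C)C)[C@H]1[C@@H](OC(=O)/C(C)=C/C)C/C(C)=C\C(=O)O
F5 | step 19 | S-phenyl thioester of F4 | C=C1C(=O)O[C@H]([C@@H](O)/C(C)=C\[Sn](C)(C)C)[C@H]1[C@@H](OC(=O)/C(C)=C/C)C/C(C)=C\C(=O)Sc1ccccc1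
F0 | step 14 | none | none
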